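**Strategy.** The route rests on disconnecting the cyclohexene ring of the octahydronaphthalene (C1–C2–C3=C4–C4a–C8a) by a retro-[4+2]. Its C3=C4 double bond lies between the C1–C2 and C4a–C8a bonds, and C1 carries the acyl carbonyl of the tetramic acid, so the ring is a Diels–Alder retron. The precursor is an acyclic (2E,8E,10E,12E,14E)-pentaenoyl tetramic acid in which only the C6 methyl and the two threonine centres are in place. A Diels–Alderase of the Fsa2 family (Phm7-type decalin synthase) folds it through the endo transition state with the 6-methyl axial, which the substrate alone disfavours. One operation sets C1, C2, C4a and C8a and closes both carbocycles.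

Key step: step 9

Assumption: the 3-acyltetramic acid is written throughout as the 4-hydroxy enol tautomer of the target string, and a recombinant Phm7-type Diels–Alderase is taken to be obtainable by heterologous expression and to accept the N–H, threonine-derived substrate 14.

**Step 1**
Reactants: 1 (R)-citronellal, (3R)-3,7-dimethyloct-6-enal
Product: 2 (1E,4R)-1-iodo-4,8-dimethylnona-1,7-diene
Conditions: CrCl2 (6 equiv), CHI3 (2 equiv), 1,4-dioxane/THF 6:1, 0 °C to rt, dark
Reagents that add atoms: iodoform, IC(I)I
Why: Takai iodo-olefination, in which the geminal dichromium reagent adds to the aldehyde and anti-elimination should give the E-iodoalkene; the methyl-bearing centre is β to the carbonyl and is not touched, and the trisubstituted alkene is inert.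

**Step 2**
Reactants: 2 (1E,4R)-1-iodo-4,8-dimethylnona-1,7-diene
Product: 3 (4R,6E)-7-iodo-4-methylhept-6-enal
Conditions: OsO4 (2 mol %), NaIO4 (4 equiv), 2,6-lutidine, 1,4-dioxane/H2O 3:1, rt
Reagents that add atoms: sodium periodate, [Na+].[O-]I(=O)(=O)=O; osmium tetroxide, O=[Os](=O)(=O)=O (catalytic oxygen carrier)
Why: Lemieux–Johnson cleavage, in which osmium tetroxide should dihydroxylate the electron-rich trisubstituted alkene far faster than the electron-poor 1,2-disubstituted iodoalkene and periodate cleaves the diol to the aldehyde.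

**Step 3**
Reactants: 4 (2E,4E)-hexa-2,4-dienal (sorbaldehyde)
Product: 5 2-[(1E,3E,5E)-hepta-1,3,5-trien-1-yl]-4,4,5,5-tetramethyl-1,3,2-dioxaborolane
Conditions: Cl2CHBpin (2 equiv), CrCl2 (8 equiv), LiI (additive), THF, rt, dark
Reagents that add atoms: 2-(dichloromethyl)-4,4,5,5-tetramethyl-1,3,2-dioxaborolane, ClC(Cl)B1OC(C)(C)C(C)(C)O1
Why: Takai–Utimoto boryl olefination, the boron counterpart of step 1, which should add one carbon to the dienal as an E-alkenylboronate and leave the two existing E double bonds unchanged.

**Step 4**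
Reactants: 3 (4R,6E)-7-iodo-4-methylhept-6-enal; 5 2-[(1E,3E,5E)-hepta-1,3,5-trien-1-yl]-4,4,5,5-tetramethyl-1,3,2-dioxaborolane
Product: 6 (4R,6E,8E,10E,12E)-4-methyltetradeca-6,8,10,12-tetraenal
Conditions: Pd(dppf)Cl2 (5 mol %), K3PO4, THF/H2O, rt, degassed, dark
Reagents that add atoms: none
Why: Suzuki–Miyaura coupling of an alkenyl iodide with an alkenylboronate, which proceeds with retention at both sp2 carbons and so should give the all-E tetraene; the aldehyde tolerates the mild phosphate base at room temperature.

**Step 5**
Reactants: 7 2-(diethoxyphosphoryl)propanoic acid (racemic); 8 Meldrum's acid (2,2-dimethyl-1,3-dioxane-4,6-dione)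
Product: 10 S-tert-butyl 4-(diethoxyphosphoryl)-3-oxopentanethioate, via acyl Meldrum's acid 9 (not isolated)
Conditions: DCC, DMAP, CH2Cl2, 0 °C to rt, filter; then t-BuSH, toluene, 90 °C
Reagents that add atoms: 2-methylpropane-2-thiol, CC(C)(C)S
Why: carbodiimide-mediated C-acylation of Meldrum's acid, then thermal cycloreversion of the adduct to an acylketene (loss of acetone and carbon dioxide) that the thiol traps as the β-ketothioester; the phosphonate-bearing centre is racemic and is destroyed in step 6.

**Step 6**
Reactants: 6 (4R,6E,8E,10E,12E)-4-methyltetradeca-6,8,10,12-tetraenal; 10 S-tert-butyl 4-(diethoxyphosphoryl)-3-oxopentanethioate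
Product: 11 S-tert-butyl (4E,8R,10E,12E,14E,16E)-4,8-dimethyl-3-oxooctadeca-4,10,12,14,16-pentaenethioate
Conditions: NaH (2.2 equiv relative to 10), THF, 0 °C; then 6, 0 °C to rt, dark; aq. NH4Cl
Reagents that add atoms: none
Why: Horner–Wadsworth–Emmons olefination through the dianion of the β-keto phosphonate, whose phosphonate-stabilised terminus reacts with the aldehyde; the α-methyl ketophosphonate should give the E trisubstituted enone with the chain trans to the carbonyl.

**Step 7**
Reactants: 11 S-tert-butyl (4E,8R,10E,12E,14E,16E)-4,8-dimethyl-3-oxooctadeca-4,10,12,14,16-pentaenethioate; 12 methyl L-threoninate hydrochloride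
Product: 13 methyl (2S,3R)-2-{[(4E,8R,10E,12E,14E,16E)-4,8-dimethyl-3-oxooctadeca-4,10,12,14,16-pentaenoyl]amino}-3-hydroxybutanoate
Conditions: AgOCOCF3 (1.2 equiv), Et3N (2.5 equiv), THF, 0 °C to rt, dark
Reagents that add atoms: none
Why: silver-promoted aminolysis of a tert-butyl thioester, in which the thiophilic silver salt activates the acyl–sulfur bond at or below room temperature so that the polyene is not heated; the amine should be acylated in preference to the secondary alcohol and neither threonine centre is involved.

**Step 8**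
Reactants: 13 methyl (2S,3R)-2-{[(4E,8R,10E,12E,14E,16E)-4,8-dimethyl-3-oxooctadeca-4,10,12,14,16-pentaenoyl]amino}-3-hydroxybutanoate
Product: 14 (5S)-3-[(2E,6R,8E,10E,12E,14E)-2,6-dimethylhexadeca-2,8,10,12,14-pentaenoyl]-4-hydroxy-5-[(1R)-1-hydroxyethyl]-1,5-dihydro-2H-pyrrol-2-one
Conditions: KOtBu (2.2 equiv), t-BuOH/THF, 0 °C to rt, 20 min, dark; cold dilute HCl to pH 3, rapid extraction, crude product kept cold in DMSO and used at once
Reagents that add atoms: none
Why: Lacey–Dieckmann cyclisation, in which the β-ketoamide enolate attacks the methyl ester (5-exo-trig) to close the pyrrolidine-2,4-dione ring and the product is drawn out of the equilibrium as its stabilised tetramate anion; short exposure to base at room temperature should preserve C5.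

**Step 9**
Reactants: 14 (5S)-3-[(2E,6R,8E,10E,12E,14E)-2,6-dimethylhexadeca-2,8,10,12,14-pentaenoyl]-4-hydroxy-5-[(1R)-1-hydroxyethyl]-1,5-dihydro-2H-pyrrol-2-one
Product: 15 (5S)-3-{[(1R,2S,4aR,6R,8aS)-1,6-dimethyl-2-[(1E,3E)-penta-1,3-dien-1-yl]-1,2,4a,5,6,7,8,8a-octahydronaphthalen-1-yl]carbonyl}-4-hydroxy-5-[(1R)-1-hydroxyethyl]-1,5-dihydro-2H-pyrrol-2-one (CNP0298257.2)
Conditions: recombinant Diels–Alderase of the Fsa2 family (Phm7-type decalin synthase, 2 mol %), Tris-HCl buffer pH 7.5, 5% DMSO, 25 °C, dark, argon; then pH 3, EtOAc, reversed-phase HPLC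
Reagents that add atoms: none
Why: Diels–Alderases of the Fsa2 family bind linear 3-polyenoyltetramic acids of this type and catalyse their concerted, asynchronous intramolecular [4+2] cycloaddition, the closest known reactions being the decalin-forming steps of equisetin-type and phomasetin-type biosynthesis. The cyclohexene ring closes as the [4+2] adduct of the C8=C9–C10=C11 diene and the C2=C3 enoyl dienophile of the side chain (new bonds C2–C11 and C3–C8, which become C1–C2 and C4a–C8a of the decalin), and the cyclohexane ring closes in the same event because the four-carbon tether C4–C7 spans C3 and C8. The E dienophile fixes the C1/C8a relationship and the E,E diene the C2/C4a relationship suprafacially, and the endo orientation of the acyl carbonyl gives the trans ring fusion. The absolute sense, and with it the configuration of C1, C2, C4a and C8a relative to the existing C6 methyl, is set by the active-site pocket, which folds the tether as the chair that carries the 6-methyl axial. This is the selectivity the step needs, because without the protein the endo transition state with the methyl equatorial is preferred and leads to the diastereomer inverted at all four new centres; the background reaction is held back by keeping 14 as its tetramate anion at pH 7.5, dilute and in the dark. Periselectivity for the proximal diene of the tetraene is secured by ring size, since only that diene gives a six-membered tether ring.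

**Compound list**

1 | (R)-citronellal, (3R)-3,7-dimethyloct-6-enal | C[C@H](CCC=C(C)C)CC=O | starting material
2 | (1E,4R)-1-iodo-4,8-dimethylnona-1,7-diene | I/C=C/C[C@H](C)CCC=C(C)C | intermediate
3 | (4R,6E)-7-iodo-4-methylhept-6-enal | I/C=C/C[C@H](C)CCC=O | intermediate
4 | (2E,4E)-hexa-2,4-dienal (sorbaldehyde) | C/C=C/C=C/C=O | starting material
5 | 2-[(1E,3E,5E)-hepta-1,3,5-trien-1-yl]-4,4,5,5-tetramethyl-1,3,2-dioxaborolane | C/C=C/C=C/C=C/B1OC(C)(C)C(C)(C)O1 | intermediate
6 | (4R,6E,8E,10E,12E)-4-methyltetradeca-6,8,10,12-tetraenal | C/C=C/C=C/C=C/C=C/C[C@H](C)CCC=O | intermediate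
7 | 2-(diethoxyphosphoryl)propanoic acid (racemic) | CCOP(=O)(OCC)C(C)C(=O)O | starting material
8 | Meldrum's acid, 2,2-dimethyl-1,3-dioxane-4,6-dione | CC1(C)OC(=O)CC(=O)O1 | starting material
9 | 5-[2-(diethoxyphosphoryl)-1-hydroxypropylidene]-2,2-dimethyl-1,3-dioxane-4,6-dione (acyl Meldrum's acid) | CCOP(=O)(OCC)C(C)C(O)=C1C(=O)OC(C)(C)OC1=O | intermediate (not isolated)
10 | S-tert-butyl 4-(diethoxyphosphoryl)-3-oxopentanethioate (racemic) | CCOP(=O)(OCC)C(C)C(=O)CC(=O)SC(C)(C)C | intermediate
11 | S-tert-butyl (4E,8R,10E,12E,14E,16E)-4,8-dimethyl-3-oxooctadeca-4,10,12,14,16-pentaenethioate | C/C=C/C=C/C=C/C=C/C[C@H](C)CC/C=C(\C)C(=O)CC(=O)SC(C)(C)C | intermediate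
12 | methyl L-threoninate hydrochloride, methyl (2S,3R)-2-amino-3-hydroxybutanoate hydrochloride | Cl.N[C@@H]([C@@H](C)O)C(=O)OC | starting material
13 | methyl (2S,3R)-2-{[(4E,8R,10E,12E,14E,16E)-4,8-dimethyl-3-oxooctadeca-4,10,12,14,16-pentaenoyl]amino}-3-hydroxybutanoate | C/C=C/C=C/C=C/C=C/C[C@H](C)CC/C=C(\C)C(=O)CC(=O)N[C@@H]([C@@H](C)O)C(=O)OC | intermediate
14 | (5S)-3-[(2E,6R,8E,10E,12E,14E)-2,6-dimethylhexadeca-2,8,10,12,14-pentaenoyl]-4-hydroxy-5-[(1R)-1-hydroxyethyl]-1,5-dihydro-2H-pyrrol-2-one | C/C=C/C=C/C=C/C=C/C[C@H](C)CC/C=C(\C)C(=O)C1=C(O)[C@H]([C@@H](C)O)NC1=O | intermediate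
15 | (5S)-3-{[(1R,2S,4aR,6R,8aS)-1,6-dimethyl-2-[(1E,3E)-penta-1,3-dien-1-yl]-1,2,4a,5,6,7,8,8a-octahydronaphthalen-1-yl]carbonyl}-4-hydroxy-5-[(1R)-1-hydroxyethyl]-1,5-dihydro-2H-pyrrol-2-one | C/C=C/C=C/[C@H]1C=C[C@H]2C[C@H](C)CC[C@@H]2[C@@]1(C)C(=O)C1=C(O)[C@H]([C@@H](C)O)NC1=O | target

**Step count.** Total: 9 steps. Longest linear sequence: 7 steps (steps 1, 2, 4, 6, 7, 8 and 9, from 1 to 15); steps 3 and 5 prepare the two coupling partners 5 and 10.

**Steps most likely to fail**

Step 9. The protein may bind the threonine-derived substrate poorly or turn it over slowly. The uncatalysed cycloaddition, which follows the substrate's own preference for the chair with the methyl equatorial, would then compete and erode the facial selectivity. The fallback gives up catalyst control. It sets out from 14, which is left to cyclise without protein as the free acid in toluene at 40 °C with a trace of BHT in the dark. Both endo, trans-fused adducts should form: the (1S,2R,4aS,6R,8aR) diastereomer of the target F1 as the main product and 15 as the minor one. The two are separated by preparative reversed-phase HPLC, and the route is rejoined at 15.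

Step 8. The base may epimerise C5, eliminate the threonine hydroxyl, or leave the freshly formed enoyl tetramic acid long enough for it to cyclise by itself during work-up. The fallback closes the heterocycle before the polyene is attached. It sets out from 10 and 12, which are joined under the conditions of step 7 to give methyl N-[4-(diethoxyphosphoryl)-3-oxopentanoyl]-L-threoninate F2. Lacey–Dieckmann cyclisation of this robust compound (KOtBu, t-BuOH) should give (5S)-3-[2-(diethoxyphosphoryl)propanoyl]-4-hydroxy-5-[(1R)-1-hydroxyethyl]-1,5-dihydro-2H-pyrrol-2-one F3, whose configuration at C5 can be checked at leisure. Horner–Wadsworth–Emmons olefination of the polyanion of F3 (KOtBu, 4 equiv, THF, 0 °C to rt) with aldehyde 6 then delivers the potassium salt of 14, and the route is rejoined at 14.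

Step 1. The chromium iodo-olefination may not be E-selective enough, and a Z-iodoalkene that cannot be removed would carry a wrong diene geometry into the cycloaddition substrate. The fallback replaces the olefination by an alkyne hydrometalation. It sets out from 1, which is homologated with the Ohira–Bestmann reagent (dimethyl (1-diazo-2-oxopropyl)phosphonate, K2CO3, MeOH) to (4R)-4,8-dimethylnon-7-en-1-yne F4. Hydrozirconation of the terminal alkyne with Cp2Zr(H)Cl in THF and iodinolysis with I2 should give the E-iodoalkene by syn addition, with the trisubstituted alkene untouched, and the route is rejoined at 2.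

**Further compounds**

F1 | step 9 | (5S)-3-{[(1S,2R,4aS,6R,8aR)-1,6-dimethyl-2-[(1E,3E)-penta-1,3-dien-1-yl]-1,2,4a,5,6,7,8,8a-octahydronaphthalen-1-yl]carbonyl}-4-hydroxy-5-[(1R)-1-hydroxyethyl]-1,5-dihydro-2H-pyrrol-2-one | C/C=C/C=C/[C@@H]1C=C[C@@H]2C[C@H](C)CC[C@H]2[C@]1(C)C(=O)C1=C(O)[C@H]([C@@H](C)O)NC1=O
F2 | step 8 | methyl N-[4-(diethoxyphosphoryl)-3-oxopentanoyl]-L-threoninate | CCOP(=O)(OCC)C(C)C(=O)CC(=O)N[C@@H]([C@@H](C)O)C(=O)OC
F3 | step 8 | (5S)-3-[2-(diethoxyphosphoryl)propanoyl]-4-hydroxy-5-[(1R)-1-hydroxyethyl]-1,5-dihydro-2H-pyrrol-2-one | CCOP(=O)(OCC)C(C)C(=O)C1=C(O)[C@H]([C@@H](C)O)NC1=O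
F4 | step 1 | (4R)-4,8-dimethylnon-7-en-1-yne | C#CC[C@H](C)CCC=C(C)C
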